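A direct plan would O-alkylate vanillin A1 with a tertiary propargylic chloride to the aryl propargyl ether A2, condense A2 with 2,4-dihydroxyacetophenone A3 to the 2'-hydroxychalcone A4, convert A4 into the isoflavone A5 by an oxidative 1,2-aryl shift with a salt of trivalent thallium and acid cyclisation, and close the chromene last by a thermal propargyl Claisen cascade.
Weak step, the oxidative 1,2-aryl shift of A4: it would need a full equivalent of a toxic thallium salt, and this oxidant would meet a terminal alkyne and two free phenols, so oxythallation and ring oxidation would compete.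
Weak step, the aldol condensation that gives A4: the unprotected resorcinol ketone A3 would react as a phenoxide dianion whose enolate is a poor nucleophile, so a large excess of hydroxide and days of reaction would be needed.
Weak step, the final chromene closure on A5: the complete isoflavone with its free 7-OH would be held near 190 °C in the last step, where any loss hits the most valuable material.

**Retrosynthetic overview**
Feature used: C3 of pyranone ring C is the one carbon bonded to C2, to C4 and to C1' of ring B (ring A = benzo ring of the chromone, ring B = methoxylated benzene ring, ring D = dimethylpyran); without C3, rings A and C are the commercial 6-hydroxy-1-benzofuran-3(2H)-one.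
Key disconnection: C3 is inserted as a single carbon atom between C2 and C4 by an aryl chlorocarbene that already carries the finished B/D chromene; the step forms C2–C3 and C3–C4 and expands a furan to the pyranone, whereas O1–C2 and C3–C1' are present from the start.
The carbene carbon is the nitrile carbon of 8-methoxy-2,2-dimethyl-2H-chromene-6-carbonitrile (nitrile, amidine, chlorodiazirine); ring D is closed first, in one step, by annulation of vanillonitrile with an enal acetal.
Ring order: D (step 1), then C last by 5-to-6 ring expansion (step 5); rings A and B are bought.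
The design has no aldol on a resorcinol ketone, no aryl shift, no thallium and no terminal alkyne; the only hot step is the first, on a small nitrile, and the last step runs at 50 °C.

Key step: step 5

Remark on the chemistry: aryl chlorodiazirines are energetic, so the diazirine would be kept in cold solution and never concentrated to dryness; vanillonitrile, 1,1-diethoxy-3-methylbut-2-ene and 6-hydroxy-1-benzofuran-3(2H)-one are assumed to be commercial.

Step 1
Reactants: 1 4-hydroxy-3-methoxybenzonitrile (vanillonitrile); 2 1,1-diethoxy-3-methylbut-2-ene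
Product: 5 8-methoxy-2,2-dimethyl-2H-chromene-6-carbonitrile, via C-alkylated phenol 3 (not isolated), via o-quinone methide 4 (not isolated)
Conditions: 2 (2 equiv), 3-picoline (0.5 equiv), p-xylene, 140 °C, 24 h, EtOH distilled off
Reagents that add atoms: none
Why: Pyridine-base-mediated chromenylation of a phenol with an enal acetal (formal [3+3] annulation: C-alkylation at the only free ortho carbon, loss of ethanol to the o-quinone methide, oxa-6π electrocyclisation), a reaction type established for 4-cyanophenol, should close ring D in one step on a robust nitrile, and no stereocentre is formed.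

Step 2
Reactants: 5 8-methoxy-2,2-dimethyl-2H-chromene-6-carbonitrile
Product: 7 8-methoxy-2,2-dimethyl-2H-chromene-6-carboximidamide hydrochloride, via lithium disilylamidinate 6 (not isolated)
Conditions: LiN(SiMe3)2 (1.5 equiv), THF, 0 °C to rt, 16 h; then HCl (4 M in dioxane, 5 equiv), 0 °C, 1 h; trituration with Et2O
Reagents that add atoms: lithium bis(trimethylsilyl)amide, [Li]N([Si](C)(C)C)[Si](C)(C)C; hydrogen chloride, Cl
Why: Amidine synthesis from an aryl nitrile, in which the silylamide adds to the nitrile to give the N,N'-disilylamidinate and anhydrous HCl removes both silyl groups to leave the amidinium chloride, while the short, cold acid treatment should leave the chromene alkene untouched.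

Step 3
Reactants: 7 8-methoxy-2,2-dimethyl-2H-chromene-6-carboximidamide hydrochloride
Product: 10 3-chloro-3-(8-methoxy-2,2-dimethyl-2H-chromen-6-yl)-3H-diazirine, via N,N'-dichloroamidine 8 (not isolated), via 1-chloro-1H-diazirine 9 (not isolated)
Conditions: LiCl (5 equiv), DMSO, aq NaOCl (saturated with NaCl, 6 equiv), pentane overlay, 0 °C to rt, 1 h, dark; pentane extraction, short silica plug, stored as a cold solution
Reagents that add atoms: sodium hypochlorite, [Na+].[O-]Cl; lithium chloride, [Li+].[Cl-]
Why: Graham oxidation, in which double N-chlorination, base-induced N–N bond formation to the 1-chloro-1H-diazirine and return of chloride at carbon give the 3-chloro-3H-diazirine, and at the high pH and short contact time the uncatalysed attack of hypochlorite on the chromene alkene should be slow.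

Step 4
Reactants: 11 6-hydroxy-1-benzofuran-3(2H)-one
Product: 12 3,6-bis[(tert-butyldimethylsilyl)oxy]-1-benzofuran
Conditions: TBSOTf (2.3 equiv), Et3N (3 equiv), CH2Cl2, 0 °C to rt, 1 h; filtration through basic alumina
Reagents that add atoms: tert-butyldimethylsilyl trifluoromethanesulfonate, CC(C)(C)[Si](C)(C)OS(=O)(=O)C(F)(F)F
Why: Soft enolisation and O-silylation of the coumaranone (driven by aromatisation to the benzofuran) together with silylation of the phenol, so that one reagent turns C2=C3 into an electron-rich enol ether and masks the later 7-OH.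

Step 5
Reactants: 10 3-chloro-3-(8-methoxy-2,2-dimethyl-2H-chromen-6-yl)-3H-diazirine; 12 3,6-bis[(tert-butyldimethylsilyl)oxy]-1-benzofuran
Product: 17 7-hydroxy-3-(8-methoxy-2,2-dimethyl-2H-chromen-6-yl)-4H-chromen-4-one, via aryl chlorocarbene 13 (not isolated), via chlorocyclopropane 14 (not isolated), via siloxybenzopyrylium chloride 15 (not isolated), via 7-silyl ether 16 (not isolated)
Conditions: 12 (2 equiv), Na2CO3 (3 equiv), MeCN, 50 °C, dark; 10 (1 equiv) in MeCN added over 4 h, then 8 h; then K2CO3 (0.5 equiv), MeOH, 0 °C to rt, 1 h; AcOH quench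
Reagents that add atoms: none
Why: Proposed new method: mild thermolysis of 10 should release N2 and the singlet aryl chlorocarbene 13, which adds [2+1] to the most electron-rich π bond present, the doubly oxygen-substituted C2=C3 bond of benzofuran 12, to give chlorocyclopropane 14; ionisation of the C–Cl bond, assisted by the para-alkoxyaryl group, then triggers disrotatory cyclopropyl-to-allyl cation opening of the bond between the two former alkene carbons, which ends in the aromatic 4-siloxybenzopyrylium chloride 15, and chloride removes the silyl group from O4 to leave the chromone carbonyl of 16. The closest known reaction types are the Ciamician–Dennstedt ring expansion of indoles and pyrroles to 3-arylquinolines and 3-arylpyridines with aryl chlorodiazirines and the dihalocarbene homologation of cyclic silyl enol ethers to 2-halocycloalkenones; a 3-siloxybenzofuran is at once a five-membered heteroarene and a silyl enol ether, so both precedents should carry over. Ring C is not closed by a cyclisation but arises by 5-to-6 ring expansion, in which C2–C3 and C3–C4 (chromone numbering) are formed and the former C2–C3 bond of the benzofuran is broken. Regiochemistry is fixed by the mechanism, because only the cyclopropane bond opposite the carbene carbon can open, so the aryl-bearing carbon must end between C2 and C4 and the isoflavone, not the flavone, results. The step needs chemoselectivity for the enol ether over the chromene alkenes of 10 and of the product, which the twofold excess of the far more nucleophilic 12 and the slow addition of 10 should secure, and it needs both C1 epimers of 14 to open, which the cation-stabilising aryl group and the aromatic cation make likely. Methanolic K2CO3 finally cleaves the phenolic silyl ether of 16, and the two stereocentres of 14 are lost on ring opening, so none has to be controlled.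

**Compound list**
1 | 4-hydroxy-3-methoxybenzonitrile (vanillonitrile) | COc1cc(C#N)ccc1O | starting material
2 | 1,1-diethoxy-3-methylbut-2-ene | CCOC(OCC)C=C(C)C | starting material
3 | 3-(1-ethoxy-3-methylbut-2-en-1-yl)-4-hydroxy-5-methoxybenzonitrile (racemic) | CCOC(C=C(C)C)c1cc(C#N)cc(OC)c1O | intermediate
4 | (3Z)-5-methoxy-3-(3-methylbut-2-en-1-ylidene)-4-oxocyclohexa-1,5-diene-1-carbonitrile | CC(C)=C/C=C1/C=C(C#N)C=C(OC)C1=O | intermediate
5 | 8-methoxy-2,2-dimethyl-2H-chromene-6-carbonitrile | COc1cc(C#N)cc2c1OC(C)(C)C=C2 | intermediate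
6 | lithium N,N'-bis(trimethylsilyl)-8-methoxy-2,2-dimethyl-2H-chromene-6-carboximidamidate | COc1cc(C(=N[Si](C)(C)C)N([Li])[Si](C)(C)C)cc2c1OC(C)(C)C=C2 | intermediate
7 | 8-methoxy-2,2-dimethyl-2H-chromene-6-carboximidamide hydrochloride | COc1cc(C(=N)N)cc2c1OC(C)(C)C=C2.Cl | intermediate
8 | N,N'-dichloro-8-methoxy-2,2-dimethyl-2H-chromene-6-carboximidamide | COc1cc(C(=NCl)NCl)cc2c1OC(C)(C)C=C2 | intermediate
9 | 1-chloro-3-(8-methoxy-2,2-dimethyl-2H-chromen-6-yl)-1H-diazirine | COc1cc(C2=NN2Cl)cc2c1OC(C)(C)C=C2 | intermediate
10 | 3-chloro-3-(8-methoxy-2,2-dimethyl-2H-chromen-6-yl)-3H-diazirine | COc1cc(C2(Cl)N=N2)cc2c1OC(C)(C)C=C2 | intermediate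
11 | 6-hydroxy-1-benzofuran-3(2H)-one | O=C1COc2cc(O)ccc21 | starting material
12 | 3,6-bis[(tert-butyldimethylsilyl)oxy]-1-benzofuran | CC(C)(C)[Si](C)(C)Oc1ccc2c(O[Si](C)(C)C(C)(C)C)coc2c1 | intermediate
13 | chloro(8-methoxy-2,2-dimethyl-2H-chromen-6-yl)carbene (singlet) | COc1cc([C]Cl)cc2c1OC(C)(C)C=C2 | intermediate
14 | 4,6b-bis[(tert-butyldimethylsilyl)oxy]-1-chloro-1-(8-methoxy-2,2-dimethyl-2H-chromen-6-yl)-1a,6b-dihydro-1H-cyclopropa[b][1]benzofuran (racemic, both C1 epimers) | CC(C)(C)[Si](C)(C)Oc1ccc2c(c1)OC1C(Cl)(c3cc(OC)c4OC(C)(C)C=Cc4c3)C21O[Si](C)(C)C(C)(C)C | intermediate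
15 | 4,7-bis[(tert-butyldimethylsilyl)oxy]-3-(8-methoxy-2,2-dimethyl-2H-chromen-6-yl)chromenylium chloride | CC(C)(C)[Si](C)(C)Oc1ccc2c(O[Si](C)(C)C(C)(C)C)c(-c3cc(OC)c4OC(C)(C)C=Cc4c3)c[o+]c2c1.[Cl-] | intermediate
16 | 7-[(tert-butyldimethylsilyl)oxy]-3-(8-methoxy-2,2-dimethyl-2H-chromen-6-yl)-4H-chromen-4-one | COc1cc(-c2coc3cc(O[Si](C)(C)C(C)(C)C)ccc3c2=O)cc2c1OC(C)(C)C=C2 | intermediate
17 | 7-hydroxy-3-(8-methoxy-2,2-dimethyl-2H-chromen-6-yl)-4H-chromen-4-one | COc1cc(-c2coc3cc(O)ccc3c2=O)cc2c1OC(C)(C)C=C2 | target

Total step count: 5. Longest linear sequence: 4 steps (steps 1, 2, 3 and 5); step 4 is a one-step branch.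

**Steps most likely to fail**

Step 5 (Proposed new method). The carbene may be consumed by azine formation with unreacted diazirine or by cyclopropanation of a chromene alkene before it meets the enol ether, and a chlorocyclopropane that does form may be hydrolysed instead of opening. The fallback uses known chemistry; it sets out from 2 (with commercial 4-bromo-2-methoxyphenol in place of 1) and comes back to the route at 17. 4-Bromo-2-methoxyphenol would be condensed with 2 under the conditions of step 1 to 6-bromo-8-methoxy-2,2-dimethyl-2H-chromene F1. Miyaura borylation (B2pin2, Pd(dppf)Cl2, KOAc, dioxane, 85 °C) would turn F1 into 2-(8-methoxy-2,2-dimethyl-2H-chromen-6-yl)-4,4,5,5-tetramethyl-1,3,2-dioxaborolane F2. Commercial 1-[2-hydroxy-4-(methoxymethoxy)phenyl]ethanone would be condensed with DMF-DMA to (E)-3-(dimethylamino)-1-[2-hydroxy-4-(methoxymethoxy)phenyl]prop-2-en-1-one F3 and cyclised with I2 to 3-iodo-7-(methoxymethoxy)-4H-chromen-4-one F4. Suzuki–Miyaura coupling of F2 with F4 (Pd(PPh3)4, Na2CO3, DME/H2O, 80 °C) would give 3-(8-methoxy-2,2-dimethyl-2H-chromen-6-yl)-7-(methoxymethoxy)-4H-chromen-4-one F5, and HCl in MeOH at 40 °C would release 17.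

Step 1. The electron-poor, ortho-substituted phenol may be C-alkylated too slowly, so that the acetal is lost to elimination and oligomerisation before the annulation takes place. The fallback sets out from 1 and comes back at 5, and it reverses the order of bond formation (O–C first, C–C second). 1 would be O-alkylated with 3-chloro-3-methylbut-1-yne (DBU, CuCl2·2H2O cat., MeCN, 0 °C to rt) to 3-methoxy-4-[(2-methylbut-3-yn-2-yl)oxy]benzonitrile F6. F6 would be heated (1,2-dichlorobenzene, 180 °C) so that propargyl Claisen rearrangement, 1,5-hydrogen shift and oxa-6π electrocyclisation give 5.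

Step 3. Hypochlorite may chlorinate or epoxidise the electron-rich chromene alkene, and the para-alkoxyaryl diazirine may lose nitrogen during extraction. The fallback sets out from 1 and comes back at 16; ring D would be closed after the carbon insertion, so that neither the oxidation nor the carbene meets an alkene. The propargyl ether 3-methoxy-4-[(2-methylbut-3-yn-2-yl)oxy]benzonitrile F6 (from 1 as described for step 1) would be converted as in step 2 into 3-methoxy-4-[(2-methylbut-3-yn-2-yl)oxy]benzenecarboximidamide hydrochloride F7 and as in step 3 into 3-chloro-3-{3-methoxy-4-[(2-methylbut-3-yn-2-yl)oxy]phenyl}-3H-diazirine F8. Insertion into 12 under the conditions of step 5, stopped before the methanolysis, would give 7-[(tert-butyldimethylsilyl)oxy]-3-{3-methoxy-4-[(2-methylbut-3-yn-2-yl)oxy]phenyl}-4H-chromen-4-one F9. Heating F9 (PhNEt2, 185 °C) would close the chromene by the propargyl Claisen cascade and give 16, from which the methanolysis of step 5 leads to 17.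

**Further compounds**
F1 | step 5 | 6-bromo-8-methoxy-2,2-dimethyl-2H-chromene | COc1cc(Br)cc2c1OC(C)(C)C=C2
F2 | step 5 | 2-(8-methoxy-2,2-dimethyl-2H-chromen-6-yl)-4,4,5,5-tetramethyl-1,3,2-dioxaborolane | COc1cc(B2OC(C)(C)C(C)(C)O2)cc2c1OC(C)(C)C=C2
F3 | step 5 | (E)-3-(dimethylamino)-1-[2-hydroxy-4-(methoxymethoxy)phenyl]prop-2-en-1-one | COCOc1ccc(C(=O)/C=C/N(C)C)c(O)c1
F4 | step 5 | 3-iodo-7-(methoxymethoxy)-4H-chromen-4-one | COCOc1ccc2c(c1)occ(I)c2=O
F5 | step 5 | 3-(8-methoxy-2,2-dimethyl-2H-chromen-6-yl)-7-(methoxymethoxy)-4H-chromen-4-one | COc1cc(-c2coc3cc(OCOC)ccc3c2=O)cc2c1OC(C)(C)C=C2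
F6 | step 1 | 3-methoxy-4-[(2-methylbut-3-yn-2-yl)oxy]benzonitrile | COc1cc(C#N)ccc1OC(C)(C)C#C
F7 | step 3 | 3-methoxy-4-[(2-methylbut-3-yn-2-yl)oxy]benzenecarboximidamide hydrochloride | COc1cc(C(=N)N)ccc1OC(C)(C)C#C.Cl
F8 | step 3 | 3-chloro-3-{3-methoxy-4-[(2-methylbut-3-yn-2-yl)oxy]phenyl}-3H-diazirine | COc1cc(C2(Cl)N=N2)ccc1OC(C)(C)C#C
F9 | step 3 | 7-[(tert-butyldimethylsilyl)oxy]-3-{3-methoxy-4-[(2-methylbut-3-yn-2-yl)oxy]phenyl}-4H-chromen-4-one | COc1cc(-c2coc3cc(O[Si](C)(C)C(C)(C)C)ccc3c2=O)ccc1OC(C)(C)C#C
A1 | direct plan | vanillin (4-hydroxy-3-methoxybenzaldehyde) | COc1cc(C=O)ccc1O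
A2 | direct plan | 3-methoxy-4-[(2-methylbut-3-yn-2-yl)oxy]benzaldehyde | COc1cc(C=O)ccc1OC(C)(C)C#C
A3 | direct plan | 2,4-dihydroxyacetophenone | CC(=O)c1ccc(O)cc1O
A4 | direct plan | (E)-1-(2,4-dihydroxyphenyl)-3-{3-methoxy-4-[(2-methylbut-3-yn-2-yl)oxy]phenyl}prop-2-en-1-one | COc1cc(/C=C/C(=O)c2ccc(O)cc2O)ccc1OC(C)(C)C#C
A5 | direct plan | 7-hydroxy-3-{3-methoxy-4-[(2-methylbut-3-yn-2-yl)oxy]phenyl}-4H-chromen-4-one | COc1cc(-c2coc3cc(O)ccc3c2=O)ccc1OC(C)(C)C#C
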